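**Retrosynthetic overview**
1. Target ⇐ 8‑hydroxy macrolactone + tiglic acid (late esterification).
2. Ten‑membered carbocycle and α‑methylene‑γ‑butyrolactone ⇐ one C6–C7 bond, formed by a chromium‑electrocatalytic intramolecular allylation/lactonization of a (Z)‑enal onto a 2‑(bromomethyl)enoate (sets C6 and C7 from C8/C10).
3. Allyl bromide ⇐ Morita–Baylis–Hillman/SN2′ from a C7 aldehyde; 3(2H)‑furanone ⇐ 5‑endo oxa‑Michael of an α′‑hydroxy ynone.
4. Ynone ⇐ acetylide of (Z)‑3‑methylpent‑2‑en‑4‑yn‑1‑ol + a γ‑lactone carrying C8 (bought) and C10 (set by trans‑methylation).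
5. Ring order: sacrificial γ‑lactone template → furanone → macrocycle and methylene lactone together.

Atom labels follow germacrane numbering: C1 furanone C=O, C2=C3, C3–O–C10, C4(Me‑15)=C5 (Z), C6 (lactone O–CH), C7, C8 (ester CH), C9H2, C10 (Me‑14), C11(=C13H2)–C12(=O).

Assumption: compound 1 is bought as the trityl ether (D‑glutamic‑acid‑derived lactone); if only the 5‑hydroxymethyl lactone is in stock, one tritylation step is added.

**Step 1**
Reactants: 1, (R)‑5‑[(trityloxy)methyl]dihydrofuran‑2(3H)‑one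
Product: 2, (5R)‑3‑[(tert‑butyldimethylsilyl)oxy]‑5‑[(trityloxy)methyl]dihydrofuran‑2(3H)‑one (C3 epimer mixture, used as such)
Conditions: LDA, THF, −78 °C; TBSCl, DMPU, −78→0 °C; pentane filtration; mCPBA, NaHCO3, CH2Cl2, −20→0 °C
Reagents that add atoms: TBSCl, CC(C)(C)[Si](C)(C)Cl; mCPBA, OOC(=O)c1cccc(Cl)c1
Why: Rubottom oxidation – the lactone ketene silyl acetal is epoxidised and collapses with O→O silyl shift to the α‑silyloxy lactone; the C3 configuration is irrelevant because C3 is re‑enolised in step 2.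

**Step 2**
Reactants: 2
Product: 3, (3R,5R)‑3‑[(tert‑butyldimethylsilyl)oxy]‑3‑methyl‑5‑[(trityloxy)methyl]dihydrofuran‑2(3H)‑one (Me trans, OTBS cis to CH2OTr)
Conditions: LDA, THF, −78 °C; MeI, DMPU, −78→−40 °C
Reagents that add atoms: iodomethane, CI
Why: Lactone enolate alkylation – MeI attacks the tetrasubstituted enolate anti to the bulky C5 CH2OTr group (1,3‑trans induction), which fixes C10 as R under control of the purchased C8 centre.

**Step 3**
Reactants: 4, (Z)‑3‑methylpent‑2‑en‑4‑yn‑1‑ol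
Product: 5, (Z)‑3‑methyl‑5‑(trityloxy)pent‑3‑en‑1‑yne
Conditions: TrCl, Et3N, DMAP (cat.), CH2Cl2, rt
Reagents that add atoms: trityl chloride, ClC(c1ccccc1)(c1ccccc1)c1ccccc1
Why: Standard O‑tritylation of the primary allylic alcohol; the Z‑alkene is untouched.

**Step 4**
Reactants: 3; 5
Product: 6, (R)‑2‑[(R)‑2‑(TBS‑oxy)‑3‑(trityloxy)propyl]‑2‑methyl‑5‑[(Z)‑4‑(trityloxy)but‑2‑en‑2‑yl]furan‑3(2H)‑one
Conditions: 5, n‑BuLi, THF, −78 °C; add 3, −78→−20 °C; then HMPA, →23 °C; aq NH4Cl
Reagents that add atoms: none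
Why: Acetylide mono‑addition opens the lactone to the α′‑silyloxy ynone C8 alkoxide, a 1,5 O→O silyl migration (1,3‑diol type) frees the tertiary C10 alkoxide, and this closes irreversibly by 5‑endo‑dig oxa‑Michael addition to the 3(2H)‑furanone; no stereocentre is touched.

**Step 5**
Reactants: 6
Product: 7, (R)‑2‑[(R)‑2‑(TBS‑oxy)‑3‑hydroxypropyl]‑5‑[(Z)‑4‑hydroxybut‑2‑en‑2‑yl]‑2‑methylfuran‑3(2H)‑one
Conditions: TsOH·H2O (cat.), MeOH/CH2Cl2 1:1, 0 °C
Reagents that add atoms: none
Why: Acid‑catalysed methanolysis of both trityl ethers; the secondary TBS ether and the vinylogous ester survive at 0 °C.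

**Step 6**
Reactants: 7
Product: 8, (Z)‑3‑{(R)‑5‑[(R)‑2‑(TBS‑oxy)‑3‑oxopropyl]‑5‑methyl‑4‑oxo‑4,5‑dihydrofuran‑2‑yl}but‑2‑enal (dialdehyde)
Conditions: Dess–Martin periodinane, NaHCO3, CH2Cl2, 0 °C→rt
Reagents that add atoms: none
Why: Buffered Dess–Martin oxidation of both primary alcohols gives the (Z)‑enal and the α‑silyloxy aldehyde without epimerisation or Z/E isomerisation.

**Step 7**
Reactants: 8; 9, methyl acrylate
Product: 10, methyl (4R)‑4‑(TBS‑oxy)‑3‑hydroxy‑2‑methylene‑5‑{(R)‑2‑methyl‑3‑oxo‑5‑[(Z)‑4‑oxobut‑2‑en‑2‑yl]‑2,3‑dihydrofuran‑2‑yl}pentanoate (C3/C7 epimers)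
Conditions: DABCO (1 equiv), methyl acrylate (excess), MeOH (cat.), rt
Reagents that add atoms: none (9 is a reactant)
Why: Morita–Baylis–Hillman reaction – the DABCO–acrylate zwitterion adds only to the saturated, inductively activated aldehyde (the β,β‑disubstituted enal is a poor MBH electrophile); the new C7 carbinol centre is irrelevant because C7 becomes sp2 in step 8.

**Step 8**
Reactants: 10
Product: 11, methyl (R,Z)‑2‑(bromomethyl)‑4‑(TBS‑oxy)‑5‑{(R)‑2‑methyl‑3‑oxo‑5‑[(Z)‑4‑oxobut‑2‑en‑2‑yl]‑2,3‑dihydrofuran‑2‑yl}pent‑2‑enoate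
Conditions: MsCl, Et3N, CH2Cl2, −20 °C; then LiBr, THF, 0 °C
Reagents that add atoms: lithium bromide, [Li+].[Br-]
Why: Mesylation then SN2′ displacement by bromide (allylic transposition) gives the thermodynamically preferred conjugated (Z)‑2‑(bromomethyl)enoate.

**Step 9**
Reactants: 11
Product: 12, 8‑O‑TBS‑8‑desacyl macrolactone: 10‑membered carbocycle, furanone bridge and trans‑fused α‑methylene‑γ‑butyrolactone, with the target's spatial configuration at C6, C7, C8, C10 (CIP 6R,7S,8R,10R; the C7 label differs from the target only because of the silyl ether)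
Conditions: CrCl2 (20 mol %), TMSCl (3 equiv), n‑Bu4NBr, DMF/THF, undivided cell, RVC cathode/Al anode, −1.0 V vs Ag/AgCl (≈2.2 F mol⁻¹), 11 added over 10 h to 2 mM, rt; then PPTS
Reagents that add atoms: none
Why: Proposed new method: a chromium‑electrocatalytic intramolecular Nozaki–Hiyama (Barbier‑type) allylation–lactonization. Cathodically generated Cr(II) abstracts Br to give an allyl radical that a second Cr(II) traps as a C13‑bound allyl‑Cr(III); this adds to the C6 aldehyde through C7 in a chair‑like transition state (E‑allylchromium, anti addition → 6,7‑trans lactone), with H‑8 in the allyl plane (A1,3 strain) and the C9 tether anti to the forming bond, giving the natural C7/C8 relationship. The C6 alkoxide lactonises onto the methyl ester and TMSCl releases Cr(III) for re‑reduction; the closest known chemistry is intermolecular Cr‑catalysed electroreductive NHK coupling and stoichiometric Cr(II)/In Barbier lactonizations of 2‑(bromomethyl)acrylates.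

**Step 10**
Reactants: 12
Product: 13, (6R,7R,8R,10R)‑8‑hydroxy macrolactone (8‑desacyl target)
Conditions: HF·pyridine, pyridine/THF, 0 °C→rt
Reagents that add atoms: none
Why: Buffered fluoride cleavage of the secondary silyl ether; non‑basic conditions spare the α‑methylene lactone and the furanone.

**Step 11**
Reactants: 13; 14, tiglic acid [(E)‑2‑methylbut‑2‑enoic acid]
Product: 15, atripliciolide tiglate (target)
Conditions: 2,4,6‑trichlorobenzoyl chloride, Et3N, THF; then 13, DMAP, toluene, rt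
Reagents that add atoms: none (14 is a reactant)
Why: Yamaguchi esterification of the hindered C8 alcohol with retention of configuration; the tiglate E‑geometry is the stable isomer.

**Compound list**
1 | (R)‑5‑[(trityloxy)methyl]dihydrofuran‑2(3H)‑one | O=C1CC[C@H](COC(c2ccccc2)(c2ccccc2)c2ccccc2)O1 | starting material
2 | (5R)‑3‑(TBS‑oxy)‑5‑[(trityloxy)methyl]dihydrofuran‑2(3H)‑one | O=C1C(O[Si](C)(C)C(C)(C)C)C[C@H](COC(c2ccccc2)(c2ccccc2)c2ccccc2)O1 | intermediate
3 | (3R,5R)‑3‑(TBS‑oxy)‑3‑methyl‑5‑[(trityloxy)methyl]dihydrofuran‑2(3H)‑one | C[C@@]1(O[Si](C)(C)C(C)(C)C)C[C@H](COC(c2ccccc2)(c2ccccc2)c2ccccc2)OC1=O | intermediate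
4 | (Z)‑3‑methylpent‑2‑en‑4‑yn‑1‑ol | C#C/C(C)=C\CO | starting material
5 | (Z)‑3‑methyl‑5‑(trityloxy)pent‑3‑en‑1‑yne | C#C/C(C)=C\COC(c1ccccc1)(c1ccccc1)c1ccccc1 | intermediate
6 | furanone with C8‑OTBS, C6‑ and C7‑OTr | C(/C=C(/C)C1=CC(=O)[C@@](C)(C[C@@H](O[Si](C)(C)C(C)(C)C)COC(c2ccccc2)(c2ccccc2)c2ccccc2)O1)OC(c1ccccc1)(c1ccccc1)c1ccccc1 | intermediate
7 | furanone diol | OC/C=C(/C)C1=CC(=O)[C@@](C)(C[C@@H](O[Si](C)(C)C(C)(C)C)CO)O1 | intermediate
8 | furanone dialdehyde | O=C/C=C(/C)C1=CC(=O)[C@@](C)(C[C@@H](O[Si](C)(C)C(C)(C)C)C=O)O1 | intermediate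
9 | methyl acrylate | C=CC(=O)OC | starting material
10 | Baylis–Hillman adduct | O=C/C=C(/C)C1=CC(=O)[C@@](C)(C[C@@H](O[Si](C)(C)C(C)(C)C)C(O)C(=C)C(=O)OC)O1 | intermediate
11 | (Z)‑allyl bromide enal | O=C/C=C(/C)C1=CC(=O)[C@@](C)(C[C@@H](O[Si](C)(C)C(C)(C)C)/C=C(\CBr)C(=O)OC)O1 | intermediate
12 | 8‑O‑TBS macrolactone | C=C1C(=O)O[C@@H]2/C=C(/C)C3=CC(=O)[C@@](C)(C[C@@H](O[Si](C)(C)C(C)(C)C)[C@@H]12)O3 | intermediate
13 | 8‑hydroxy macrolactone | C=C1C(=O)O[C@@H]2/C=C(/C)C3=CC(=O)[C@@](C)(C[C@@H](O)[C@@H]12)O3 | intermediate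
14 | tiglic acid | C/C=C(\C)C(=O)O | starting material
15 | atripliciolide tiglate | C=C1C(=O)O[C@@H]2/C=C(/C)C3=CC(=O)[C@@](C)(C[C@@H](OC(=O)/C(C)=C/C)[C@@H]12)O3 | target

**Totals**
Total steps: 11. Longest linear sequence: 10 (steps 1, 2, 4–11 from 1); step 3 is a one‑step branch.

**Three steps most likely to fail**
- **Step 9 (proposed new step).** Risks are 1,4‑elimination or over‑reduction of the dienal, and the wrong C6/C7 diastereomer. Fallback with known chemistry: postpone furanone formation, carry the open α′‑silyloxy ynone through to the bromo‑aldehyde, close the ten‑membered ring on this more flexible enyne with stoichiometric CrCl2 or indium (classical Barbier macrolactonization), and form the furanone last by Au(I)‑catalysed transannular oxa‑Michael cyclization.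
- **Step 4.** Risks are slow addition to the hindered lactone and an incomplete silyl relay. Fallback: abandon the relay, cleave the C10 silyl ether with TBAF (which triggers furanone closure with free 8‑OH) and install the C8 TBS ether in a separate step (+1 step).
- **Step 7.** Risks are a slow MBH on the α‑silyloxy aldehyde and Z→E drift or competing reaction of the enal. Fallback: protect C6–OH as a PMB ether instead of trityl so C7 is oxidised and homologated alone, install the acrylate by vinylalumination (DIBAL/NMO, methyl propiolate), and unveil and oxidise C6 only after the bromide is in place (+1–2 steps).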